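**Plan**

- Retrosynthesis: the one-carbon CH2 bridge is first written as a ketone (a helper). The dihydropyran is then cut at O–C(spiro) and CH2–CH(i-Pr), a hetero-Diels–Alder disconnection, giving an exocyclic-methylene bicyclo[3.1.1]heptanone and an oxadiene made from syncarpic acid and isobutyraldehyde.
- The bicycle is cut at the bridgehead CH–C(=CH2) bond, giving a cyclobutanone silyl enol ether that carries a but-3-ynyl chain. That chain is cut from the cyclobutanone α-carbon.
- Forward ring order: purchased cyclobutane, then the six-membered carbocycle (completing the bicyclo[3.1.1]heptane), then the dihydropyran onto the preformed cyclohexanetrione, then removal of the ketone helper.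
- Enabling feature: the CH2 bridge of the four-membered ring is bonded to the bridgehead CH. As a carbonyl (silyl enol ether) it makes that CH a carbon nucleophile, while the spiro carbon (bonded to O and to the pyran CH2) sits at the oxidation level of the internal carbon of a terminal alkyne.
- Stereochemistry: the cyclobutane CH comes from a RAMP-hydrazone alkylation, and the bridgehead CH follows from the cis-only bridge closure. The spiro carbon and CH(i-Pr) come from the cycloaddition (face anti to the gem-dimethyl bridge, bridgehead side exo).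

Key step: step 7

Remark: the sense of induction in step 4 is assigned by analogy with cycloalkanone SAMP/RAMP hydrazone alkylations (SAMP gives R when the ring carbon outranks the new chain); if the cyclobutanone azaenolate reacted with the opposite sense, SAMP would be used instead.

**Route**

Step 1
Reactants: 1 1-(2,4,6-trihydroxyphenyl)ethan-1-one
Product: 2 6-acetyl-2,2,4,4-tetramethylcyclohexane-1,3,5-trione (drawn as its enol)
Conditions: NaOMe (excess), MeI (excess), MeOH, 0 °C → reflux
Reagents that add atoms: iodomethane, CI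
Why: exhaustive dearomatizing C-methylation of the phloroglucinol polyanion places two geminal methyl pairs on the ring carbons that flank the acyl-bearing carbon.

Step 2
Reactants: 2 6-acetyl-2,2,4,4-tetramethylcyclohexane-1,3,5-trione
Product: 3 2,2,4,4-tetramethylcyclohexane-1,3,5-trione (syncarpic acid)
Conditions: 6 M HCl (aq), reflux
Reagents that add atoms: none
Why: acid-mediated retro-Claisen deacylation of the 2-acyl-1,3-dione leaves the free CH2 between two carbonyls.

Step 3
Reactants: 4 3,3-dimethylcyclobutan-1-one; 5 (R)-1-amino-2-(methoxymethyl)pyrrolidine (RAMP)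
Product: 6 (R)-N-(3,3-dimethylcyclobutylidene)-2-(methoxymethyl)pyrrolidin-1-amine
Conditions: neat, 60 °C, then water removed in vacuo
Reagents that add atoms: none
Why: hydrazone condensation (first stage of the Enders SAMP/RAMP method); the ketone is symmetric, so no C=N isomers arise.

Step 4
Reactants: 6 (R)-N-(3,3-dimethylcyclobutylidene)-2-(methoxymethyl)pyrrolidin-1-amine; 7 (4-bromobut-1-yn-1-yl)trimethylsilane
Product: 8 (R)-N-[(E,2S)-3,3-dimethyl-2-[4-(trimethylsilyl)but-3-yn-1-yl]cyclobutylidene]-2-(methoxymethyl)pyrrolidin-1-amine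
Conditions: LiN(i-Pr)2, THF, 0 °C; then 7, −100 °C → rt
Reagents that add atoms: none
Why: Enders RAMP-hydrazone alkylation, in which the lithium azaenolate, held rigid by chelation to the methoxymethyl arm, is alkylated by the primary bromide on its open face and so sets the (S) α-carbon.

Step 5
Reactants: 8 (R)-N-[(E,2S)-3,3-dimethyl-2-[4-(trimethylsilyl)but-3-yn-1-yl]cyclobutylidene]-2-(methoxymethyl)pyrrolidin-1-amine
Product: 10 (2S)-2-(but-3-yn-1-yl)-3,3-dimethylcyclobutan-1-one, via terminal-alkyne hydrazone 9 (not isolated)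
Conditions: K2CO3 (cat.), MeOH, rt; then saturated aqueous oxalic acid, Et2O, rt
Reagents that add atoms: water, O
Why: carbonate-catalysed methanolysis of the C(sp)–Si bond frees the alkyne while the hydrazone still shields the α-stereocentre from base, and two-phase oxalic acid hydrolysis then cleaves the hydrazone without epimerization.

Step 6
Reactants: 10 (2S)-2-(but-3-yn-1-yl)-3,3-dimethylcyclobutan-1-one
Product: 11 {[(4S)-4-(but-3-yn-1-yl)-3,3-dimethylcyclobut-1-en-1-yl]oxy}tri(propan-2-yl)silane
Conditions: LiN(SiMe3)2, THF, −78 °C; i-Pr3SiOTf, −78 → 0 °C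
Reagents that add atoms: triisopropylsilyl trifluoromethanesulfonate, CC(C)[Si](C(C)C)(C(C)C)OS(=O)(=O)C(F)(F)F
Why: kinetic deprotonation by the bulky amide takes place at the free α-CH2, not at the hindered α-CH (so the stereocentre is untouched) nor at the less acidic alkyne C–H, and O-silylation gives the regiodefined silyl enol ether.

Step 7
Reactants: 11 {[(4S)-4-(but-3-yn-1-yl)-3,3-dimethylcyclobut-1-en-1-yl]oxy}tri(propan-2-yl)silane
Product: 12 (1R,5S)-7,7-dimethyl-2-methylidenebicyclo[3.1.1]heptan-6-one
Conditions: (Ph3P)AuCl (10 mol%), AgBF4 (10 mol%), toluene/MeOH (10:1), 40 °C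
Reagents that add atoms: none
Why: Cationic monovalent gold binds the terminal alkyne, the silyl enol ether carbon (the future bridgehead CH) attacks the internal alkyne carbon (the future spiro carbon) anti to the metal, and methanol then takes the silyl group from the silyloxocarbenium ion and protonates the vinyl–gold bond to release the exocyclic methylene and the catalyst. The closest known reaction type is the gold-catalysed carbocyclization of cyclic silyl enol ethers onto pendant alkynes (a Conia-ene-type reaction), which is established for bridged bicyclic ketones. The new six-membered carbocycle closes in the 6-exo-dig mode (6-enolexo when counted through the gem-dimethyl carbon), and since both ends of the tether already sit on the four-membered ring this one closure completes the bicyclo[3.1.1]heptane. The only new stereocentre is the bridgehead CH, controlled by the existing (S)-CH of the cyclobutene: the three-carbon tether reaches the enol ether carbon only on its own face, so the bridge can only be cis. The step needs 6-exo over 7-endo regioselectivity, which the Markovnikov polarization of the terminal alkyne secures, and C–C bond formation ahead of protodesilylation or alkyne solvolysis, which the bulky triisopropylsilyl group and the short tether should secure.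

Step 8
Reactants: 12 (1R,5S)-7,7-dimethyl-2-methylidenebicyclo[3.1.1]heptan-6-one; 3 2,2,4,4-tetramethylcyclohexane-1,3,5-trione; 13 2-methylpropanal
Product: 15 (1S,2S,4'S,5S)-6',6',7,7,8',8'-hexamethyl-4'-(propan-2-yl)-3',4'-dihydrospiro[bicyclo[3.1.1]heptane-2,2'-chromene]-5',6,7'(6'H,8'H)-trione, via isobutylidenesyncarpic acid 14 (not isolated)
Conditions: 3 and 13 in excess, ethylenediammonium diacetate (10 mol%), toluene, 90 °C, sealed tube
Reagents that add atoms: none
Why: Knoevenagel condensation gives the electron-poor 1-oxadiene 14, which adds to the 1,1-disubstituted alkene of 12 in an inverse-electron-demand hetero-Diels–Alder reaction with oxygen bonding to the more substituted carbon; approach on the face anti to the gem-dimethyl bridge (past the flat carbonyl bridge) sets the spiro carbon as S, and the orientation with the bulky bridgehead side exo and the ring CH2 endo places the isopropyl group cis to that CH2 and sets CH(i-Pr) as S.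

Step 9
Reactants: 15 (1S,2S,4'S,5S)-6',6',7,7,8',8'-hexamethyl-4'-(propan-2-yl)-3',4'-dihydrospiro[bicyclo[3.1.1]heptane-2,2'-chromene]-5',6,7'(6'H,8'H)-trione
Product: 17 (1S,2S,4'S,5R)-6,6,6',6',8',8'-hexamethyl-4'-(propan-2-yl)-3',4'-dihydrospiro[bicyclo[3.1.1]heptane-2,2'-chromene]-5',7'(6'H,8'H)-dione, via tosylhydrazone 16 (not isolated)
Conditions: 4-methylbenzenesulfonohydrazide, EtOH, 50 °C; then catecholborane, CHCl3, 0 °C → rt; NaOAc·3H2O, reflux
Reagents that add atoms: none
Why: condensation should occur only at the strained, exposed four-ring ketone (the other ketone lies between two quaternary carbons and the third carbonyl is a vinylogous ester), and hydride reduction of the tosylhydrazone followed by acetate-induced loss of sulfinate and N2 (a mild Wolff–Kishner-type deoxygenation) turns C=O into CH2 without touching a stereocentre.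

**Compound list**

1 | 1-(2,4,6-trihydroxyphenyl)ethan-1-one | CC(=O)c1c(O)cc(O)cc1O | starting material
2 | 6-acetyl-2,2,4,4-tetramethylcyclohexane-1,3,5-trione (enol form) | CC(=O)C1=C(O)C(C)(C)C(=O)C(C)(C)C1=O | intermediate
3 | 2,2,4,4-tetramethylcyclohexane-1,3,5-trione (syncarpic acid) | CC1(C)C(=O)CC(=O)C(C)(C)C1=O | intermediate
4 | 3,3-dimethylcyclobutan-1-one | CC1(C)CC(=O)C1 | starting material
5 | (R)-1-amino-2-(methoxymethyl)pyrrolidine (RAMP) | COC[C@H]1CCCN1N | starting material
6 | (R)-N-(3,3-dimethylcyclobutylidene)-2-(methoxymethyl)pyrrolidin-1-amine | CC1(C)CC(=NN2CCC[C@@H]2COC)C1 | intermediate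
7 | (4-bromobut-1-yn-1-yl)trimethylsilane | C[Si](C)(C)C#CCCBr | starting material
8 | (R)-N-[(E,2S)-3,3-dimethyl-2-[4-(trimethylsilyl)but-3-yn-1-yl]cyclobutylidene]-2-(methoxymethyl)pyrrolidin-1-amine | C[Si](C)(C)C#CCC[C@@H]1/C(=N/N2CCC[C@@H]2COC)CC1(C)C | intermediate
9 | (R)-N-[(E,2S)-2-(but-3-yn-1-yl)-3,3-dimethylcyclobutylidene]-2-(methoxymethyl)pyrrolidin-1-amine (not isolated) | C#CCC[C@@H]1/C(=N/N2CCC[C@@H]2COC)CC1(C)C | intermediate
10 | (2S)-2-(but-3-yn-1-yl)-3,3-dimethylcyclobutan-1-one | C#CCC[C@@H]1C(=O)CC1(C)C | intermediate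
11 | {[(4S)-4-(but-3-yn-1-yl)-3,3-dimethylcyclobut-1-en-1-yl]oxy}tri(propan-2-yl)silane | C#CCC[C@@H]1C(O[Si](C(C)C)(C(C)C)C(C)C)=CC1(C)C | intermediate
12 | (1R,5S)-7,7-dimethyl-2-methylidenebicyclo[3.1.1]heptan-6-one | C=C1CC[C@@H]2C(=O)[C@H]1C2(C)C | intermediate
13 | 2-methylpropanal | CC(C)C=O | starting material
14 | 2,2,4,4-tetramethyl-6-(2-methylpropylidene)cyclohexane-1,3,5-trione (not isolated) | CC(C)C=C1C(=O)C(C)(C)C(=O)C(C)(C)C1=O | intermediate
15 | (1S,2S,4'S,5S)-6',6',7,7,8',8'-hexamethyl-4'-(propan-2-yl)-3',4'-dihydrospiro[bicyclo[3.1.1]heptane-2,2'-chromene]-5',6,7'(6'H,8'H)-trione | CC(C)[C@@H]1C[C@]2(CC[C@@H]3C(=O)[C@H]2C3(C)C)OC2=C1C(=O)C(C)(C)C(=O)C2(C)C | intermediate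
16 | 6-(4-methylbenzenesulfonyl)hydrazone of 15 (not isolated) | CC(C)[C@@H]1C[C@]2(CC[C@@H]3C(=NNS(=O)(=O)c4ccc(C)cc4)[C@H]2C3(C)C)OC2=C1C(=O)C(C)(C)C(=O)C2(C)C | intermediate
17 | (1S,2S,4'S,5R)-6,6,6',6',8',8'-hexamethyl-4'-(propan-2-yl)-3',4'-dihydrospiro[bicyclo[3.1.1]heptane-2,2'-chromene]-5',7'(6'H,8'H)-dione | CC(C)[C@@H]1C[C@]2(CC[C@@H]3C[C@H]2C3(C)C)OC2=C1C(=O)C(C)(C)C(=O)C2(C)C | target

**Summary**

Total step count: 9. Longest linear sequence: 7 steps (steps 3 to 9); the syncarpic acid branch (steps 1 and 2) joins at step 8.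

**Steps most likely to fail**

Step 7. Strain in the bridged transition state may slow the ring closure so much that methanolysis of the silyl enol ether or solvolysis of the gold-activated alkyne outruns C–C bond formation. The fallback sets out from 6 and closes the same bond oxidatively onto an alkene instead of an alkyne. The azaenolate of 6 (LiN(i-Pr)2, THF) is alkylated with 4-bromobut-1-ene to give (R)-N-[(E,2S)-2-(but-3-en-1-yl)-3,3-dimethylcyclobutylidene]-2-(methoxymethyl)pyrrolidin-1-amine F1. Two-phase oxalic acid hydrolysis gives (2S)-2-(but-3-en-1-yl)-3,3-dimethylcyclobutan-1-one F2. Kinetic silylation (LiN(SiMe3)2, Me3SiCl, THF, −78 °C) gives {[(4S)-4-(but-3-en-1-yl)-3,3-dimethylcyclobut-1-en-1-yl]oxy}trimethylsilane F3. Oxidative cycloalkenylation of the silyl enol ether with Pd(OAc)2 (divalent palladium, catalytic, O2, DMSO, 45 °C) proceeds by 6-exo-trig carbopalladation and β-hydride elimination, and the route is rejoined at 12.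

Step 8. The β-carbonyl group lowers the electron density of the alkene, so the cycloaddition may be slow enough for self-condensation of the oxadiene or an ene-type hydrogen transfer to compete, and exo selectivity may be incomplete. The fallback sets out from 12 and removes the ketone before the cycloaddition. Wolff–Kishner reduction (N2H4·H2O, KOH, diethylene glycol, 130 → 200 °C) gives (1R,5R)-6,6-dimethyl-2-methylidenebicyclo[3.1.1]heptane F4. This electron-richer alkene is combined with 14 (made from 3 and 13 as in step 8) in a hetero-Diels–Alder reaction, and the route is rejoined at 17, so step 9 is no longer needed.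

Step 4. The basic azaenolate may remove HBr from the homopropargylic bromide (E2) instead of substituting it. The fallback sets out from 6 and builds the alkyne after the alkylation. Alkylation with 2-(2-bromoethyl)-1,3-dioxolane (LiN(i-Pr)2, THF) gives (R)-N-[(E,2S)-2-[2-(1,3-dioxolan-2-yl)ethyl]-3,3-dimethylcyclobutylidene]-2-(methoxymethyl)pyrrolidin-1-amine F5. Mild acetal hydrolysis (pyridinium p-toluenesulfonate, acetone/H2O) gives 3-[(1S,2E)-2-{[(2R)-2-(methoxymethyl)pyrrolidin-1-yl]imino}-4,4-dimethylcyclobutyl]propanal F6. Ohira–Bestmann homologation (dimethyl (1-diazo-2-oxopropyl)phosphonate, K2CO3, MeOH) converts the aldehyde into the terminal alkyne, and the route is rejoined at 9.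

**Further compounds**

F1 | step 7 | (R)-N-[(E,2S)-2-(but-3-en-1-yl)-3,3-dimethylcyclobutylidene]-2-(methoxymethyl)pyrrolidin-1-amine | C=CCC[C@@H]1/C(=N/N2CCC[C@@H]2COC)CC1(C)C
F2 | step 7 | (2S)-2-(but-3-en-1-yl)-3,3-dimethylcyclobutan-1-one | C=CCC[C@@H]1C(=O)CC1(C)C
F3 | step 7 | {[(4S)-4-(but-3-en-1-yl)-3,3-dimethylcyclobut-1-en-1-yl]oxy}trimethylsilane | C=CCC[C@@H]1C(O[Si](C)(C)C)=CC1(C)C
F4 | step 8 | (1R,5R)-6,6-dimethyl-2-methylidenebicyclo[3.1.1]heptane | C=C1CC[C@@H]2C[C@H]1C2(C)C
F5 | step 4 | (R)-N-[(E,2S)-2-[2-(1,3-dioxolan-2-yl)ethyl]-3,3-dimethylcyclobutylidene]-2-(methoxymethyl)pyrrolidin-1-amine | O1CCOC1CC[C@@H]2/C(=N/N3CCC[C@@H]3COC)CC2(C)C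
F6 | step 4 | 3-[(1S,2E)-2-{[(2R)-2-(methoxymethyl)pyrrolidin-1-yl]imino}-4,4-dimethylcyclobutyl]propanal | O=CCC[C@@H]1/C(=N/N2CCC[C@@H]2COC)CC1(C)C
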